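Rings: A is the terminal 2-hydroxy-4-methoxy-6-methylbenzoyl unit, B the central 4-acyloxy-2-methoxy-6-methylbenzoyl unit, and C the methyl 4-acyloxy-2-hydroxy-6-methylbenzoate terminus.
Cuts: the two phenolic C2–O bonds of rings A and C are cut together first. The A–B acyl–oxygen bond follows, then the B–C acyl–oxygen bond, and the ring B acid is traced back to methyl orsellinate.
Enabling feature: in the deoxy tridepside, C2–H of ring A and C2–H of ring C are the only C–H bonds ortho to a carbonyl. C6 of both rings carries CH3, and ring B has OMe at C2 and CH3 at C6.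
Forward: no ring is built. The three purchased arenes are joined B + C, then + A, by two esterifications, and both salicylate OH groups enter last by a twofold carbonyl-directed C–H oxygenation.
Stereochemistry: the target has no stereogenic element, so nothing has to be set.

Key step: step 7

Remark: the SMILES shows no stereocentre, no double-bond geometry and no hindered axis. The compound is therefore treated as achiral, and the demand for a single enantiomer is met trivially.

Step 1
Reactants: 1 methyl orsellinate (methyl 2,4-dihydroxy-6-methylbenzoate)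
Product: 2 methyl 4-(benzyloxy)-2-hydroxy-6-methylbenzoate
Conditions: BnBr (1.05 equiv), K2CO3 (1.2 equiv), acetone, reflux
Reagents that add atoms: benzyl bromide, BrCc1ccccc1
Why: Williamson ether synthesis, in which the 2-OH is tied up in a hydrogen bond to the ester carbonyl, so one equivalent of benzyl bromide with a mild carbonate base should alkylate only the more acidic and unhindered 4-OH.

Step 2
Reactants: 2 methyl 4-(benzyloxy)-2-hydroxy-6-methylbenzoate
Product: 3 methyl 4-(benzyloxy)-2-methoxy-6-methylbenzoate
Conditions: MeI (3 equiv), K2CO3 (2 equiv), DMF, 50 °C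
Reagents that add atoms: iodomethane, CI
Why: Williamson O-methylation, in which excess iodomethane in a dipolar aprotic solvent should force alkylation of the one remaining, chelated phenol, a routine operation on orsellinates.

Step 3
Reactants: 3 methyl 4-(benzyloxy)-2-methoxy-6-methylbenzoate
Product: 5 4-(benzyloxy)-2-methoxy-6-methylbenzoic acid (ring B acid), via potassium carboxylate 4 (not isolated)
Conditions: KOH (5 equiv), DMSO/H2O (4:1), 90 °C; then 1 M HCl, 0 °C, pH 2
Reagents that add atoms: potassium hydroxide, [K+].[OH-]
Why: Saponification (BAc2 ester hydrolysis) of a di-ortho-substituted benzoate calls for poorly solvated hydroxide in hot aqueous DMSO, which both ethers tolerate, and cold acidification should avoid protodecarboxylation of the electron-rich acid.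

Step 4
Reactants: 5 4-(benzyloxy)-2-methoxy-6-methylbenzoic acid; 6 methyl 4-hydroxy-2-methylbenzoate (ring C phenol)
Product: 7 methyl 4-{[4-(benzyloxy)-2-methoxy-6-methylbenzoyl]oxy}-2-methylbenzoate
Conditions: DCC (1.2 equiv), DMAP (0.2 equiv), CH2Cl2, 0 °C to rt
Reagents that add atoms: none
Why: Steglich esterification, in which DMAP converts the O-acylisourea into an acylpyridinium ion that the unhindered and fairly acidic phenol 6 should intercept, the usual way of forging depside bonds from di-ortho-substituted alkoxybenzoic acids.

Step 5
Reactants: 7 methyl 4-{[4-(benzyloxy)-2-methoxy-6-methylbenzoyl]oxy}-2-methylbenzoate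
Product: 8 methyl 4-[(4-hydroxy-2-methoxy-6-methylbenzoyl)oxy]-2-methylbenzoate
Conditions: H2 (1 atm), 10% Pd/C, EtOAc, rt
Reagents that add atoms: none
Why: Catalytic hydrogenolysis of the benzyl aryl ether runs under neutral conditions that should leave the aryl ester and the methyl ester untouched, and the molecule holds no other reducible group.

Step 6
Reactants: 8 methyl 4-[(4-hydroxy-2-methoxy-6-methylbenzoyl)oxy]-2-methylbenzoate; 9 4-methoxy-2-methylbenzoic acid (ring A acid)
Product: 10 methyl 4-({2-methoxy-4-[(4-methoxy-2-methylbenzoyl)oxy]-6-methylbenzoyl}oxy)-2-methylbenzoate (2,2''-bis-deoxy tridepside)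
Conditions: DCC (1.2 equiv), DMAP (0.2 equiv), CH2Cl2, 0 °C to rt
Reagents that add atoms: none
Why: Steglich esterification of an acid with only one ortho substituent by the single free phenol of 8, so neither hindrance nor chemoselectivity should be an issue.

Step 7
Reactants: 10 methyl 4-({2-methoxy-4-[(4-methoxy-2-methylbenzoyl)oxy]-6-methylbenzoyl}oxy)-2-methylbenzoate
Product: 12 methyl 2-hydroxy-4-({4-[(2-hydroxy-4-methoxy-6-methylbenzoyl)oxy]-2-methoxy-6-methylbenzoyl}oxy)-6-methylbenzoate (target tridepside), via bis(trifluoroacetate) 11 (not isolated)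
Conditions: [RuCl2(p-cymene)]2 (5 mol %), PhI(OCOCF3)2 (3 equiv), TFA/TFAA (3:1), 70 °C; then ice-water, EtOAc, rt
Reagents that add atoms: [bis(trifluoroacetoxy)iodo]benzene (PIFA), O=C(OI(OC(=O)C(F)(F)F)c1ccccc1)C(F)(F)F
Why: Proposed new method: carbonyl-directed Ru(II)-catalysed ortho C–H hydroxylation in TFA/TFAA is the closest known reaction type and is established for alkyl benzoates, which covers the methyl ester of ring C, whereas direction by an aryl ester (depside) carbonyl, as ring A requires, and two such oxygenations in one flask have not been shown. A cationic Ru(II) trifluoroacetate should bind each of the two carbonyl oxygens, cleave the neighbouring C–H by carboxylate-assisted metalation to a five-membered ruthenacycle, be oxidised by PIFA to Ru(IV) and release an aryl trifluoroacetate by C–O reductive elimination, so that 11 builds up and gives up both trifluoroacetyl groups to water during work-up. No ring closes and no stereocentre arises. The step needs site selectivity, and the substrate supplies it: the second ortho position of rings A and C carries CH3, ring B has no ortho C–H, the phenol-side positions within reach of the A–B carbonyl (C3 and C5 of ring B) each lie between two substituents, and the B–C carbonyl, twisted out of plane by its OMe and CH3 neighbours, is a poor ligand for six-membered metalation on ring C. The para-methoxy group of ring A feeds electron density into the depside carbonyl and should offset the weaker donor strength of an aryl ester, while the acyl group lowers the tendency of that ring to undirected oxidation ortho to OMe. Each new oxygen is capped at once as an electron-poor trifluoroacetate, which should stop over-oxidation, and TFAA keeps the medium dry, so the depside bonds, which are classically made in TFAA/TFA media, should persist.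

Compound list
1 | methyl orsellinate (methyl 2,4-dihydroxy-6-methylbenzoate) | COC(=O)c1c(C)cc(O)cc1O | starting material
2 | methyl 4-(benzyloxy)-2-hydroxy-6-methylbenzoate | COC(=O)c1c(C)cc(OCc2ccccc2)cc1O | intermediate
3 | methyl 4-(benzyloxy)-2-methoxy-6-methylbenzoate | COC(=O)c1c(C)cc(OCc2ccccc2)cc1OC | intermediate
4 | potassium 4-(benzyloxy)-2-methoxy-6-methylbenzoate (not isolated) | [K+].[O-]C(=O)c1c(C)cc(OCc2ccccc2)cc1OC | intermediate
5 | 4-(benzyloxy)-2-methoxy-6-methylbenzoic acid | OC(=O)c1c(C)cc(OCc2ccccc2)cc1OC | intermediate
6 | methyl 4-hydroxy-2-methylbenzoate | COC(=O)c1ccc(O)cc1C | starting material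
7 | methyl 4-{[4-(benzyloxy)-2-methoxy-6-methylbenzoyl]oxy}-2-methylbenzoate | COC(=O)c1ccc(OC(=O)c2c(C)cc(OCc3ccccc3)cc2OC)cc1C | intermediate
8 | methyl 4-[(4-hydroxy-2-methoxy-6-methylbenzoyl)oxy]-2-methylbenzoate | COC(=O)c1ccc(OC(=O)c2c(C)cc(O)cc2OC)cc1C | intermediate
9 | 4-methoxy-2-methylbenzoic acid | COc1ccc(C(=O)O)c(C)c1 | starting material
10 | methyl 4-({2-methoxy-4-[(4-methoxy-2-methylbenzoyl)oxy]-6-methylbenzoyl}oxy)-2-methylbenzoate | COC(=O)c1ccc(OC(=O)c2c(C)cc(OC(=O)c3ccc(OC)cc3C)cc2OC)cc1C | intermediate
11 | methyl 4-{[2-methoxy-4-({4-methoxy-2-methyl-6-[(trifluoroacetyl)oxy]benzoyl}oxy)-6-methylbenzoyl]oxy}-2-methyl-6-[(trifluoroacetyl)oxy]benzoate (not isolated) | COC(=O)c1c(C)cc(OC(=O)c2c(C)cc(OC(=O)c3c(C)cc(OC)cc3OC(=O)C(F)(F)F)cc2OC)cc1OC(=O)C(F)(F)F | intermediate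
12 | methyl 2-hydroxy-4-({4-[(2-hydroxy-4-methoxy-6-methylbenzoyl)oxy]-2-methoxy-6-methylbenzoyl}oxy)-6-methylbenzoate | COC(=O)c1c(C)cc(OC(=O)c2c(C)cc(OC(=O)c3c(C)cc(OC)cc3O)cc2OC)cc1O | target

Total step count: 7. Longest linear sequence: 7 steps (1 to 12); 6 and 9 are purchased and enter directly.

Steps most likely to fail

Step 7 (bears the label).
- Risk: metalation next to the weakly donating depside carbonyl may lag so far behind metalation at the methyl ester that the reaction stalls after one oxygenation. The anisole-type ring A may be oxidised without direction, or hot TFA may scramble the ester links by acyl exchange.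
- Fallback: it uses known chemistry only, buys both phenolic oxygens with the building blocks, sets out from acid 5 and methyl orsellinate 1, and returns at target 12. DCC/DMAP coupling of 5 with 1 should acylate only the free 4-OH of 1, because the 2-OH is chelated, and give methyl 4-{[4-(benzyloxy)-2-methoxy-6-methylbenzoyl]oxy}-2-hydroxy-6-methylbenzoate F1. Hydrogenolysis (H2, Pd/C, EtOAc) then frees the ring B phenol in methyl 2-hydroxy-4-[(4-hydroxy-2-methoxy-6-methylbenzoyl)oxy]-6-methylbenzoate F2. Carbodiimide coupling (DCC, toluene, rt) of F2 with purchased everninic acid F3 should deliver 12 directly, since only the non-chelated 4-OH of ring B is nucleophilic enough to react.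

Step 4.
- Risk: attack of the phenol on an activated carboxyl flanked by OMe and CH3 may be so slow that O-to-N acyl migration within the carbodiimide adduct consumes the acid.
- Fallback: it forms the aryl–oxygen bond instead of the acyl–oxygen bond, so the crowded carbonyl carbon is never attacked. It sets out from 5 and returns at 7. Purchased methyl 4-iodo-2-methylbenzoate F4 is oxidised with mCPBA in the presence of TsOH·H2O and trapped with anisole (CH2Cl2/CF3CH2OH, rt) to give [4-(methoxycarbonyl)-3-methylphenyl](4-methoxyphenyl)iodonium tosylate F5. Acid 5 is deprotonated with t-BuOK in toluene to the salt 4 and heated with F5 (110–130 °C). This is the known metal-free O-arylation of carboxylates with diaryliodonium salts. Ligand coupling at iodine(III) should transfer the electron-poorer, ester-bearing aryl group to the carboxylate oxygen and give 7.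

Step 3.
- Risk: addition of hydroxide to the shielded ester carbonyl may need such forcing conditions that protodecarboxylation of the electron-rich acid sets in during heating or acidification.
- Fallback: a redox detour that sets out from 3 and returns at 5. LiAlH4 (THF, 0 °C) should reduce the ester to [4-(benzyloxy)-2-methoxy-6-methylphenyl]methanol F6. MnO2 (CH2Cl2, rt) oxidises this to 4-(benzyloxy)-2-methoxy-6-methylbenzaldehyde F7. Pinnick oxidation (NaClO2, NaH2PO4, 2-methyl-2-butene, t-BuOH/H2O, rt) then gives 5 under mild, buffered conditions.

Further compounds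
F1 | step 7 | methyl 4-{[4-(benzyloxy)-2-methoxy-6-methylbenzoyl]oxy}-2-hydroxy-6-methylbenzoate | COC(=O)c1c(C)cc(OC(=O)c2c(C)cc(OCc3ccccc3)cc2OC)cc1O
F2 | step 7 | methyl 2-hydroxy-4-[(4-hydroxy-2-methoxy-6-methylbenzoyl)oxy]-6-methylbenzoate | COC(=O)c1c(C)cc(OC(=O)c2c(C)cc(O)cc2OC)cc1O
F3 | step 7 | everninic acid (2-hydroxy-4-methoxy-6-methylbenzoic acid, purchased) | COc1cc(C)c(C(=O)O)c(O)c1
F4 | step 4 | methyl 4-iodo-2-methylbenzoate (purchased) | COC(=O)c1ccc(I)cc1C
F5 | step 4 | [4-(methoxycarbonyl)-3-methylphenyl](4-methoxyphenyl)iodonium tosylate | COC(=O)c1ccc([I+]c2ccc(OC)cc2)cc1C.Cc1ccc(S(=O)(=O)[O-])cc1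
F6 | step 3 | [4-(benzyloxy)-2-methoxy-6-methylphenyl]methanol | COc1cc(OCc2ccccc2)cc(C)c1CO
F7 | step 3 | 4-(benzyloxy)-2-methoxy-6-methylbenzaldehyde | COc1cc(OCc2ccccc2)cc(C)c1C=O
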